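The closed, stirred vessel takes a racemate of the two substrates with partner, protic impurity and the single-handed free catalyst. The decision before charging it is whether this recipe, left to the end of the time allowed, can reach the wanted excess or must be changed first.

| flask | left-handed substrate | right-handed substrate | partner | protic impurity | free catalyst | remark | time |
|---|---|---|---|---|---|---|---|
| midnight | 0.025 M | 0.025 M | 0.15 M | 5 mM | 1.2 mM | run made earlier |  |
| dawn | 0.10 M | 0.10 M | 0.15 M | 5 mM | 1.2 mM | run made earlier |  |
| winter | 0.050 M | 0.050 M | 0.15 M | 10 mM | 1.2 mM | run made earlier |  |
| flask | 0.050 M | 0.050 M | 0.150 M | 5.00 mM | 1.2 mM |  | 50 min |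

| run | time / min | right-handed substrate / % | left-handed substrate / % | left-handed product / % |
|---|---|---|---|---|
| midnight | 3.00 | 49.1 | 47.8 | 0 |
| midnight | 8.00 | 51.1 | 44.5 | 6.5 |
| midnight | 15.0 | 50.4 | 42.4 | 10.6 |
| midnight | 40.0 | 48.6 | 33.0 | 17.8 |
| dawn | 5.00 | 51.1 | 45.9 | 3.7 |
| dawn | 15.0 | 50.2 | 41.4 | 7.0 |
| dawn | 25.0 | 51.0 | 37.6 | 11.6 |
| dawn | 40.0 | 50.0 | 34.5 | 14.8 |
| winter | 5.00 | 49.7 | 45.8 | 2.7 |
| winter | 15.0 | 49.6 | 41.4 | 10.5 |
| winter | 25.0 | 50.0 | 36.6 | 13.7 |
| winter | 40.0 | 49.6 | 33.8 | 15.7 |

(standard deviation of a reading: 1 percentage point)

- free catalyst is single-handed; left-handed substrate and right-handed substrate are mirror images of each other, charged as a racemate, each of them at the stated concentration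
- the numbers in the tables scatter by 1 percentage point (one standard deviation)

1. whether the excess of right-handed substrate over left-handed substrate among what is left of the two reaches 98% by 50 min (yes / no)
2. the highest excess of right-handed substrate over left-handed substrate among what is left of the two up to 50 min

The right-handed substrate stays level, at 50.0% of the substrates charged in the dawn run at 40.0 min, so the excess among what is left can be read from one ratio, right-handed over left-handed substrate. That ratio equals one plus the excess over one minus the excess. Pooled over the midnight, dawn and winter runs at 40.0 min, it has doubled 0.549 times; this number of doublings is the half-lives spent, and an excess of 98% needs 6.63 of them.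

Run by run the count at that time reads 0.558, 0.535 and 0.553. Yet dawn had 4.00 times the substrate charge of midnight, and winter twice the protic impurity. A scatter of 1 percentage point on each reading covers those differences, so the loss of left-handed substrate looks pseudo-first-order in these readings, and neither change moves the count beyond what that scatter can show.

The pace slackens, from 0.0175 /min over the first 15.0 min to 0.0137 /min over 40.0 min. Holding the later pace, my own reckoning gives 0.686 half-lives by 50 min, far fewer than the 6.63 needed, and an excess of 23.3%. So by this reckoning the recipe as charged falls short of the wanted excess and must be changed if that excess is to be had; run unchanged, the flask serves to measure the excess this recipe does give.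

The forecast answers no and gives 22%, lower than this reckoning, having read “mild deceleration, perhaps catalyst decay or reversibility” in the same runs.

The flask gives no and 22.3%, which is 0.654 half-lives spent.

    partner + protic impurity → quenched reagent (k = 5.99 /M/min)
    partner + free catalyst + left-handed substrate → free catalyst + left-handed product (k = 97.3 /M²/min)
    partner → decomposition product (k = 3.02 × 10⁻⁵ /min)
    partner + free catalyst + right-handed substrate → free catalyst + right-handed product (k = 2.16 /M²/min)
    2 free catalyst → spent catalyst (k = 13.8 /M/min)

A neighbour flask of the same charge, stopped at 12 min, reaches 8.14%, or 0.235 half-lives, a pace of 0.0196 /min, while the flask adds the remaining 0.419 at 0.0110 /min. In the flask, protic impurity went with partner to quenched reagent at the start, the midpoint of that turnover falling at 0.782 min and the impurity standing at 1.34% of its charge at 5.00 min. Left-handed substrate went on to left-handed product over free catalyst while pairs of free catalyst became spent catalyst, free catalyst standing at 54.7% of its charge at 25.0 min and 37.7% at 50.0 min, with left-handed substrate at 31.5% of the substrates charged.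

The numbers in the tables stem from a simulated flask from invented constants.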